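## The problem

1. The target is a dearomatised acylphloroglucinol. Ring A (C-4a to C-8a, chromane numbering) is a cyclohexadienone fused through C-4a and C-8a/O-1 to the 2,2-dimethyldihydropyranone ring B. The quaternary C-6 carries a prenyl group and, through the methylene C-1′, the cyclobutane ring C (C-2′ bears C-1′, C-3′ the isopropenyl group, C-4′ is CMe2, C-5′ is CH2). C-8 carries a 3-hexanoic acid unit through the methine C-1″.
2. Ring A has three oxygenated carbons and only C-8a, the one between C-8 and C-4a, may carry the ring B oxygen. Ring B therefore has to exist before ring A is closed, or O-1 could not be told from O-5.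
3. The four stereocentres fall into three isolated sets: C-2′/C-3′ in ring C, the quaternary C-6, and C-1″. A methylene or sp2 carbons separate the sets, so control can be relayed only inside ring C, where C-3′ can fix C-2′ through the thermodynamic trans preference of a 1,2-disubstituted cyclobutane.
4. C-6 and C-1″ therefore need reagent control. C-6 is a stereocentre only because its carbonyl neighbours C-5 and C-7 end up different, so the two must be distinguished from the moment the quaternary carbon is made.
5. Several groups will not survive rough treatment. The isopropenyl group on the cyclobutane ring-expands through a cyclobutylcarbinyl cation in protic acid. The prenyl group next to the ring A enol oxygens closes to a pyran in acid. The enolised β-triketone of ring A is open to electrophiles and oxidants, and ring B can open by retro-oxa-Michael reaction in strong base. Strong protic acid is thus excluded once ring C exists.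
6. The feature that opens the key step lies in ring C. The bonds C-3′–C-4′ and C-2′–C-5′ are exactly those formed when isobutylene adds across a C-2′=C-3′ double bond. C-1′ and the isopropenyl carbon flank that bond in a 1,4 relationship, which matches the carbonyl carbon and the oxygen-bearing carbon of a 5-methylbutenolide. Lactic acid supplies that butenolide, and its stereocentre can steer the cycloaddition before it is erased.

## Retrosynthesis

**Side chain (C-8–C-1″).** Target 32 is traced to enol lactone 31 (acid closed on O-7), lactol 30 and then to core 27 plus (E)-hex-2-enal 28. C-8 of 27 is the α-carbon of a vinylogous acid and the only nucleophilic CH of the core, so the bond is polarised in its natural sense. Carrying the chain on the ring A precursor instead would make the C-8 carbanion used in ring A assembly secondary and hindered, and would leave a side-chain ester to be unmasked at the end. The precursor 27 is simpler by six carbons and one stereocentre. The forward reaction must set C-1″ under catalyst control and stay non-acidic.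

**Ring A (C-4a–C-5, then C-7–C-8).** Core 27 is opened at C-4a–C-5 to seco ester 26. 26 is cut at C-7–C-8 into half-acid 20 (used as its chloride 25) and pyranone 24. These cuts leave C-6 as an intact malonate carbon and ring B whole, so O-1 sits on C-8a from the start. Cutting next to C-6, or through ring B, would give up one of these two advantages. The forward reactions are a Claisen acylation at the γ-methyl of 24 and a Dieckmann closure through C-4a. The activated carboxyl becomes C-7 and the methyl ester C-5, which turns the configuration of the malonate carbon into that of C-6.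

**Quaternary carbon (C-6–prenyl, then C-1′–C-6).** Half-acid 20 comes from diester 18 by selective loss of the tert-butyl group. 18 is cut at the prenyl bond into malonate 16 and prenyl bromide 17. 16 is cut at C-1′–C-6 (as a C=C bond in 15) into aldehyde 13 and tert-butyl methyl malonate 14. The prenyl bond is made last because 17 is reactive enough for an asymmetric phase-transfer alkylation. The hindered ring C carbon is instead joined by condensation and conjugate reduction, which avoids an SN2 reaction at a β-branched centre. The forward alkylation must distinguish the two faces of an enolate whose ester groups differ only as methyl and tert-butyl.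

**Ring C substituents (no ring bond cut).** Aldehyde 13 is traced through amide 12, ketone 11 and trans alcohol 10 to cis alcohol 9, the aminolysis product of lactone 8. The isopropenyl C=CH2 bond is the only C–C bond cut. The order is dictated by acidity. The amide carbon (future C-2′) must be inverted while the neighbouring substituent is still a carbinol, because a ketone there would invert the wrong centre and give the enantiomeric ring. The forward sequence needs a base-stable hydroxy amide that cannot relactonise, a mild oxidation, a methylenation and a partial reduction.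

**Ring C (C-3′–C-4′ and C-2′–C-5′).** Lactone 8 is cut into (S)-5-methylfuran-2(5H)-one 6 and isobutylene 7. Cutting the other pair of ring bonds would call for an unsymmetrical diene or a 1,4-biradical with no built-in stereocontrol. This cut removes the ring, both ring stereocentres and four carbons in one step and leaves a C5 lactone and a C4 gas. The forward reaction must be head-to-tail and must occur anti to the methyl group. The cis fusion it gives is corrected at 9 → 10.

**Chiral pool and side branch.** Butenolide 6 is traced through hydroxy ester 5, Z-enoate 4 and aldehyde 3 to silyl ether 2 of ethyl (S)-lactate 1. The lactate carbon is carried unchanged into C-5 of 6. Pyranone 24 is cut at C-3–C-2 and O-1–C-8a into acetylacetone 21 and acetone 22 through hydroxy diketone 23.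

## Roads not taken

**Alternative 1:** The cut is the C-4a–C-5 bond of ring A. It leaves seco ester A1, in which ring B, the quaternary malonate carbon and the complete side chain (as a tert-butyl ester) are already present. In the forward sense a lithium amide base removes the C-8 proton of A1 and the dienolate attacks the methyl ester through C-4a, giving the tert-butyl ester A2 of the target.
- Merits: the closure is regiochemically unambiguous, all stereocentres are set beforehand, and C-1″ can come from a reliable early desymmetrisation. The end of the synthesis is shorter than steps 18–20 of the chosen plan.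
- Weak points: A1 needs a Claisen coupling between a neopentylic acyl donor and a secondary, β-branched γ-carbanion that also carries an enolisable ester. A2 must then lose a tert-butyl group in the presence of the isopropenylcyclobutane and the prenyl/enol pair. The origin of ring C is left open.
- Comparison: the chosen plan uses the same closure (step 17) on the simpler seco ester 26. Against the shorter endgame of Alternative 1 it sets an easier coupling through a primary carbanion, an acid-free last step, and a defined source of ring C.

**Alternative 2:** The cut is the C-2′–C-3′ bond of ring C. The precursor is the trans-2,5-disubstituted pyrrolidine A3, from the amino-acid pool. In the forward sense an anomeric amide reagent converts the secondary amine into an isodiazene, which loses N2; the 1,4-biradical closes to the cyclobutane ester A4.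
- Merits: no photochemistry is needed. Both ring C centres are set on a five-membered ring, and A4 already has the trans arrangement and the isopropenyl group. Steps 6–9 of the chosen plan would have no counterpart; in this respect the alternative is better.
- Weak points: the biradical has an allyl radical at one end and an α-ester radical at the other, next to a quaternary carbon. Such a long-lived species can fragment by β-scission, close at the far allyl terminus to a six-membered ring, or lose its configuration. The trans-2,5 pyrrolidine is the less accessible isomer, and A3 itself takes several steps.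
- Comparison: the chosen plan sets against the shorter functional-group sequence a ring-forming step whose regiochemistry and ring fusion are fixed by the lactone, and a stereochemical error (cis) that is corrected thermodynamically.

**Alternative 3:** The cut is the C-8–C-1″ bond together with the O-7–acyl bond. In the forward sense a chiral triazolium-derived carbene and a quinone oxidant turn aldehyde 28 into an unsaturated acyl azolium. C-8 of core 27 adds to its β-carbon and O-7 is then acylated, giving enol lactone A5, which is identical with 31.
- Merits: the chain arrives late, convergently and at the acid oxidation level, one step sooner than steps 18–19 of the chosen plan.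
- Weak points: β-alkyl enals have γ-protons and are less well-behaved acyl azolium precursors than β-aryl ones. The stoichiometric oxidant meets an electron-rich enol, and direct O-acylation of the hindered nucleophile can compete. Ring C and C-6 are not addressed.
- Comparison: the chosen plan makes the same disconnection by iminium activation of 28 and pays one extra oxidation step for an oxidant-free C–C bond formation. The carbene annulation is kept as the fallback for step 18.

Key step: step 5

Assumption: the absolute sense of the two catalyst-controlled steps (13 and 18) follows the accepted models for these catalyst families; if a model reaction shows the opposite sense, the pseudoenantiomeric (step 13) or enantiomeric (step 18) catalyst is used.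

## Route

Step 1
Reactants: 1 ethyl (S)-lactate
Product: 2 ethyl (2S)-2-[(tert-butyldimethylsilyl)oxy]propanoate
Conditions: TBSCl, imidazole, DMF, 0 °C → rt
Reagents that add atoms: tert-butyldimethylsilyl chloride, CC(C)(C)[Si](C)(C)Cl
Why: Routine silylation of a secondary alcohol; the stereocentre is not touched and the ether survives the hydride and the basic olefination that follow.

Step 2
Reactants: 2 ethyl (2S)-2-[(tert-butyldimethylsilyl)oxy]propanoate
Product: 3 (2S)-2-[(tert-butyldimethylsilyl)oxy]propanal
Conditions: iBu2AlH (1.1 equiv), CH2Cl2, −78 °C; aq. potassium sodium tartrate (KNaC4H4O6)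
Reagents that add atoms: none
Why: Partial reduction of an α-silyloxy ester through an aluminium hemiacetal that is stable at −78 °C; the aldehyde is used without delay so that the α-centre should keep its configuration.

Step 3
Reactants: 3 (2S)-2-[(tert-butyldimethylsilyl)oxy]propanal
Product: 4 methyl (2Z,4S)-4-[(tert-butyldimethylsilyl)oxy]pent-2-enoate
Conditions: (CF3CH2O)2P(O)CH2CO2Me, KN(SiMe3)2, 18-crown-6, THF, −78 °C
Reagents that add atoms: methyl bis(2,2,2-trifluoroethyl)phosphonoacetate, COC(=O)CP(=O)(OCC(F)(F)F)OCC(F)(F)F
Why: Still–Gennari olefination; fast elimination from the kinetic adduct of the electron-poor phosphonate should give the Z-enoate, the geometry needed for lactonisation.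

Step 4
Reactants: 4 methyl (2Z,4S)-4-[(tert-butyldimethylsilyl)oxy]pent-2-enoate
Product: 6 (5S)-5-methylfuran-2(5H)-one, via hydroxy ester 5 (not isolated)
Conditions: TsOH·H2O (cat.), MeOH, rt
Reagents that add atoms: none
Why: Acid-catalysed methanolysis of the silyl ether frees the hydroxyl, which the Z double bond holds next to the ester, so lactonisation follows; the lactate carbon becomes C-5 of the butenolide unchanged.

Step 5
Reactants: 6 (5S)-5-methylfuran-2(5H)-one; 7 isobutylene
Product: 8 (1S,4S,5S)-4,6,6-trimethyl-3-oxabicyclo[3.2.0]heptan-2-one
Conditions: 7 (ca. 10 equiv, condensed), acetone, hν (medium-pressure mercury lamp, Pyrex filter), −40 °C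
Reagents that add atoms: none
Why: Acetone-sensitised excitation populates the butenolide triplet, which adds to isobutylene in the classical stepwise enone–alkene [2+2] mode, well established for 2(5H)-furanones with simple and electron-rich alkenes. The first C–C bond gives a triplet 1,4-biradical; after spin inversion this either reverts to the components or collapses by radical recombination, which forms the second bond and closes the cyclobutane. The five-membered lactone can only accommodate a cis ring fusion, so the two new stereocentres (C-1 and C-5 of 8) are cis by constraint. Their absolute sense is controlled by the C-5 methyl group of 6: the alkene should approach the opposite face, which places the methyl group anti to the new ring. The step needs head-to-tail orientation (CMe2 on the β-carbon, CH2 on the α-carbon) and anti facial selectivity; the first should follow from the polarisation of the excited enone towards an electron-rich 1,1-disubstituted alkene and from the partitioning of the biradicals, the second from the shielded face, and low temperature helps both. Only the β-carbon centre (future C-3′) has to be right, because the α-carbon centre is corrected in step 7.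

Step 6
Reactants: 8 (1S,4S,5S)-4,6,6-trimethyl-3-oxabicyclo[3.2.0]heptan-2-one
Product: 9 [(1S,2S)-2-[(1S)-1-hydroxyethyl]-3,3-dimethylcyclobutyl](morpholin-4-yl)methanone
Conditions: morpholine, AlMe3, CH2Cl2, 0 → 40 °C; aq. potassium sodium tartrate (KNaC4H4O6)
Reagents that add atoms: morpholine, C1COCCN1
Why: Aminolysis of a lactone by a dimethylaluminium amide; a dialkyl amide is chosen because, unlike a hydroxy ester, it should not close back to the lactone under the basic conditions of step 7, and it can later be reduced to the aldehyde.

Step 7
Reactants: 9 [(1S,2S)-2-[(1S)-1-hydroxyethyl]-3,3-dimethylcyclobutyl](morpholin-4-yl)methanone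
Product: 10 [(1R,2S)-2-[(1S)-1-hydroxyethyl]-3,3-dimethylcyclobutyl](morpholin-4-yl)methanone
Conditions: KOtBu (3 equiv), DMSO–THF, rt → 40 °C; then 1 M HCl to pH 7
Reagents that add atoms: none
Why: Base-mediated thermodynamic epimerisation α to an amide; the amide-bearing carbon (future C-2′) is the only acidic CH, so it alone should invert to the less crowded trans isomer, while the neighbouring ring carbon and the carbinol carbon keep their configuration.

Step 8
Reactants: 10 [(1R,2S)-2-[(1S)-1-hydroxyethyl]-3,3-dimethylcyclobutyl](morpholin-4-yl)methanone
Product: 11 [(1R,2S)-2-acetyl-3,3-dimethylcyclobutyl](morpholin-4-yl)methanone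
Conditions: Dess–Martin periodinane, CH2Cl2, rt
Reagents that add atoms: none
Why: Neutral oxidation of a secondary alcohol to the methyl ketone; the ring is already trans, so the newly acidic ketone α-carbon has no driving force to invert, and the lactate stereocentre is erased only now that it has done its work.

Step 9
Reactants: 11 [(1R,2S)-2-acetyl-3,3-dimethylcyclobutyl](morpholin-4-yl)methanone
Product: 12 [(1R,2R)-3,3-dimethyl-2-(prop-1-en-2-yl)cyclobutyl](morpholin-4-yl)methanone
Conditions: Ph3PCH3Br, KOtBu, THF, 0 °C → rt
Reagents that add atoms: methyltriphenylphosphonium bromide, C[P+](c1ccccc1)(c1ccccc1)c1ccccc1.[Br-]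
Why: Wittig methylenation of a methyl ketone in the presence of an inert tertiary amide; reversible enolisation by the ylide can only return the more stable trans ketone.

Step 10
Reactants: 12 [(1R,2R)-3,3-dimethyl-2-(prop-1-en-2-yl)cyclobutyl](morpholin-4-yl)methanone
Product: 13 (1R,2R)-3,3-dimethyl-2-(prop-1-en-2-yl)cyclobutane-1-carbaldehyde
Conditions: iBu2AlH (1.2 equiv), THF, −78 °C; aq. potassium sodium tartrate (KNaC4H4O6)
Reagents that add atoms: none
Why: Partial reduction of a morpholine amide through an aluminium hemiaminal that collapses only on work-up; the volatile aldehyde is used directly, and any α-epimerisation would lead back to the trans isomer.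

Step 11
Reactants: 13 (1R,2R)-3,3-dimethyl-2-(prop-1-en-2-yl)cyclobutane-1-carbaldehyde; 14 tert-butyl methyl malonate
Product: 15 1-tert-butyl 3-methyl 2-{[(1S,2R)-3,3-dimethyl-2-(prop-1-en-2-yl)cyclobutyl]methylidene}propanedioate (E/Z mixture)
Conditions: piperidine (cat.), AcOH (cat.), 4 Å molecular sieves, toluene, 60 °C
Reagents that add atoms: none
Why: Knoevenagel condensation of an α-branched aldehyde with a malonate forms the C-1′–C-6 bond without an SN2 reaction at a hindered carbon; the alkene geometry is irrelevant and the ring carbon stays under thermodynamic (trans) control.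

Step 12
Reactants: 15 1-tert-butyl 3-methyl 2-{[(1S,2R)-3,3-dimethyl-2-(prop-1-en-2-yl)cyclobutyl]methylidene}propanedioate
Product: 16 1-tert-butyl 3-methyl 2-{[(1R,2R)-3,3-dimethyl-2-(prop-1-en-2-yl)cyclobutyl]methyl}propanedioate (both epimers at the malonate carbon)
Conditions: NaBH4, MeOH–THF, 0 °C
Reagents that add atoms: none
Why: Conjugate hydride reduction of an alkylidene malonate; the isolated isopropenyl group and the esters should be untouched at 0 °C, and the malonate CH centre is lost again in step 13.

Step 13
Reactants: 16 1-tert-butyl 3-methyl 2-{[(1R,2R)-3,3-dimethyl-2-(prop-1-en-2-yl)cyclobutyl]methyl}propanedioate; 17 prenyl bromide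
Product: 18 1-tert-butyl 3-methyl (2R)-2-{[(1S,2R)-3,3-dimethyl-2-(prop-1-en-2-yl)cyclobutyl]methyl}-2-(3-methylbut-2-en-1-yl)propanedioate
Conditions: N-(9-anthracenylmethyl)cinchonidinium chloride (10 mol%), 50% aq. KOH, toluene, −20 °C
Reagents that add atoms: none
Why: Asymmetric phase-transfer alkylation of an α-substituted tert-butyl methyl malonate with an allylic bromide; the chiral ammonium cation pairs with the enolate and should expose one face, which sets C-6, while the tert-butyl ester resists hydroxide and later allows the two carboxyls to be told apart.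

Step 14
Reactants: 18 1-tert-butyl 3-methyl (2R)-2-{[(1S,2R)-3,3-dimethyl-2-(prop-1-en-2-yl)cyclobutyl]methyl}-2-(3-methylbut-2-en-1-yl)propanedioate
Product: 20 (2S)-2-{[(1S,2R)-3,3-dimethyl-2-(prop-1-en-2-yl)cyclobutyl]methyl}-2-(methoxycarbonyl)-5-methylhex-4-enoic acid, via trimethylsilyl ester 19 (not isolated)
Conditions: Me3SiOTf, 2,6-lutidine, CH2Cl2, 0 °C → rt; then aq. buffer (pH 4)
Reagents that add atoms: none
Why: Silyl triflate-mediated cleavage of a tert-butyl ester (loss of isobutylene) under buffered, aprotic conditions, chosen over protic acid to spare the isopropenylcyclobutane and the prenyl group; the methyl ester stays and the silyl ester is hydrolysed on work-up.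

Step 15
Reactants: 21 acetylacetone; 22 acetone
Product: 24 2,2,6-trimethyl-2,3-dihydro-4H-pyran-4-one, via hydroxy diketone 23 (not isolated)
Conditions: LiN(iPr)2 (2.1 equiv), THF, 0 °C; 22, −78 °C; aq. HCl quench; crude 23 with TsOH·H2O (cat.), CH2Cl2, rt → 40 °C
Reagents that add atoms: none
Why: The β-diketone dianion undergoes aldol addition at its terminal carbon; acid then closes the tertiary hydroxyl onto the distal carbonyl (six-membered hemiketal) and dehydrates it to the vinylogous ester, which fixes the ring B oxygen on the future C-8a.

Step 16
Reactants: 20 (2S)-2-{[(1S,2R)-3,3-dimethyl-2-(prop-1-en-2-yl)cyclobutyl]methyl}-2-(methoxycarbonyl)-5-methylhex-4-enoic acid; 24 2,2,6-trimethyl-2,3-dihydro-4H-pyran-4-one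
Product: 26 methyl (2S)-2-{[(1S,2R)-3,3-dimethyl-2-(prop-1-en-2-yl)cyclobutyl]methyl}-4-(6,6-dimethyl-4-oxo-5,6-dihydro-4H-pyran-2-yl)-2-(3-methylbut-2-en-1-yl)-3-oxobutanoate, via acid chloride 25 (not isolated)
Conditions: 20, 1-chloro-N,N,2-trimethylprop-1-en-1-amine, CH2Cl2, 0 °C → rt; solution of 25 added to the lithium dienolate of 24 (2.2 equiv; LiN(SiMe3)2, THF, −78 → 0 → −78 °C), then −78 → −30 °C; AcOH quench
Reagents that add atoms: none
Why: Claisen-type C-acylation of an extended enolate at its γ-methyl carbon by a non-enolisable acid chloride made under neutral conditions; C-3 of 24 is neopentylic, and the γ-acylated product is drained from the equilibrium as its stabilised enolate, hence the second equivalent of dienolate. The carboxyl acylated here becomes C-7.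

Step 17
Reactants: 26 methyl (2S)-2-{[(1S,2R)-3,3-dimethyl-2-(prop-1-en-2-yl)cyclobutyl]methyl}-4-(6,6-dimethyl-4-oxo-5,6-dihydro-4H-pyran-2-yl)-2-(3-methylbut-2-en-1-yl)-3-oxobutanoate
Product: 27 (6R)-6-{[(1S,2R)-3,3-dimethyl-2-(prop-1-en-2-yl)cyclobutyl]methyl}-5-hydroxy-2,2-dimethyl-6-(3-methylbut-2-en-1-yl)-2,3-dihydro-4H-chromene-4,7(6H)-dione
Conditions: LiN(SiMe3)2 (2.5 equiv), THF, −78 → 0 °C; AcOH quench
Reagents that add atoms: none
Why: Dieckmann condensation: deprotonation at C-8 gives a dienolate delocalised to C-4a, which attacks the methyl ester and forms the C-4a–C-5 bond in the only six-membered closure available; formation of the acidic triketone enolate drives it, O-1 is already on C-8a, and C-6 is not touched.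

Step 18
Reactants: 27 (6R)-6-{[(1S,2R)-3,3-dimethyl-2-(prop-1-en-2-yl)cyclobutyl]methyl}-5-hydroxy-2,2-dimethyl-6-(3-methylbut-2-en-1-yl)-2,3-dihydro-4H-chromene-4,7(6H)-dione; 28 (E)-hex-2-enal
Product: 30 lactol (cyclic hemiacetal on O-7; both anomers), via Michael aldehyde 29 (not isolated)
Conditions: 28 (1.5 equiv), (S)-2-[diphenyl(trimethylsilyloxy)methyl]pyrrolidine (20 mol%), PhCO2H (20 mol%), CH2Cl2, 0 °C → rt
Reagents that add atoms: none
Why: Iminium-catalysed Michael addition of a cyclic vinylogous acid to an enal; the diaryl(silyloxy)methyl group shields one face of the E-iminium ion, so C-8 should add to the other face and give (R)-C-1″, and hemiacetal formation with O-7 drives the addition and masks the aldehyde.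

Step 19
Reactants: 30 lactol (cyclic hemiacetal on O-7)
Product: 31 enol δ-lactone (side-chain carboxyl closed on O-7)
Conditions: pyridinium chlorochromate (C5H5NH)[CrO3Cl], NaOAc, 4 Å molecular sieves, CH2Cl2, rt
Reagents that add atoms: none
Why: Oxidation of a lactol to the lactone under buffered conditions, as practised on hemiacetals from this type of Michael addition; the alkenes and the fully substituted ring A should be inert.

Step 20
Reactants: 31 enol δ-lactone (side-chain carboxyl closed on O-7)
Product: 32 (3R)-3-[(6R)-6-{[(1S,2R)-3,3-dimethyl-2-(prop-1-en-2-yl)cyclobutyl]methyl}-5-hydroxy-2,2-dimethyl-6-(3-methylbut-2-en-1-yl)-4,7-dioxo-3,4,6,7-tetrahydro-2H-chromen-8-yl]hexanoic acid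
Conditions: LiOH·H2O (3 equiv), THF–H2O, 0 °C → rt; then 1 M HCl to pH 3, 0 °C
Reagents that add atoms: lithium hydroxide, [Li+].[OH-]
Why: Hydroxide opens the activated enol ester; C-1″ is β to the carboxyl and cannot epimerise, and cold, brief acidification frees the acid while ring A returns to the 5-hydroxy-7-oxo tautomer.

## Compound list

1 | ethyl (S)-lactate | C[C@H](O)C(=O)OCC | starting material
2 | ethyl (2S)-2-[(tert-butyldimethylsilyl)oxy]propanoate | C[C@H](O[Si](C)(C)C(C)(C)C)C(=O)OCC | intermediate
3 | (2S)-2-[(tert-butyldimethylsilyl)oxy]propanal | C[C@H](O[Si](C)(C)C(C)(C)C)C=O | intermediate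
4 | methyl (2Z,4S)-4-[(tert-butyldimethylsilyl)oxy]pent-2-enoate | C[C@H](O[Si](C)(C)C(C)(C)C)/C=C\C(=O)OC | intermediate
5 | methyl (2Z,4S)-4-hydroxypent-2-enoate (not isolated) | C[C@H](O)/C=C\C(=O)OC | intermediate
6 | (5S)-5-methylfuran-2(5H)-one | C[C@@H]1OC(=O)C=C1 | intermediate
7 | isobutylene (2-methylpropene) | C=C(C)C | starting material
8 | (1S,4S,5S)-4,6,6-trimethyl-3-oxabicyclo[3.2.0]heptan-2-one (cis-fused; methyl anti to the cyclobutane) | C[C@@H]1OC(=O)[C@H]2CC(C)(C)[C@@H]12 | intermediate
9 | [(1S,2S)-2-[(1S)-1-hydroxyethyl]-3,3-dimethylcyclobutyl](morpholin-4-yl)methanone (cis) | C[C@H](O)[C@H]1[C@@H](C(=O)N2CCOCC2)CC1(C)C | intermediate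
10 | [(1R,2S)-2-[(1S)-1-hydroxyethyl]-3,3-dimethylcyclobutyl](morpholin-4-yl)methanone (trans) | C[C@H](O)[C@H]1[C@H](C(=O)N2CCOCC2)CC1(C)C | intermediate
11 | [(1R,2S)-2-acetyl-3,3-dimethylcyclobutyl](morpholin-4-yl)methanone (trans) | CC(=O)[C@H]1[C@H](C(=O)N2CCOCC2)CC1(C)C | intermediate
12 | [(1R,2R)-3,3-dimethyl-2-(prop-1-en-2-yl)cyclobutyl](morpholin-4-yl)methanone (trans) | C=C(C)[C@H]1[C@H](C(=O)N2CCOCC2)CC1(C)C | intermediate
13 | (1R,2R)-3,3-dimethyl-2-(prop-1-en-2-yl)cyclobutane-1-carbaldehyde (trans) | C=C(C)[C@H]1[C@H](C=O)CC1(C)C | intermediate
14 | tert-butyl methyl malonate | COC(=O)CC(=O)OC(C)(C)C | starting material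
15 | 1-tert-butyl 3-methyl 2-{[(1S,2R)-3,3-dimethyl-2-(prop-1-en-2-yl)cyclobutyl]methylidene}propanedioate (E/Z mixture) | C=C(C)[C@H]1[C@H](C=C(C(=O)OC)C(=O)OC(C)(C)C)CC1(C)C | intermediate
16 | 1-tert-butyl 3-methyl 2-{[(1R,2R)-3,3-dimethyl-2-(prop-1-en-2-yl)cyclobutyl]methyl}propanedioate (both epimers at the malonate carbon) | C=C(C)[C@H]1[C@H](CC(C(=O)OC)C(=O)OC(C)(C)C)CC1(C)C | intermediate
17 | prenyl bromide (1-bromo-3-methylbut-2-ene) | CC(C)=CCBr | starting material
18 | 1-tert-butyl 3-methyl (2R)-2-{[(1S,2R)-3,3-dimethyl-2-(prop-1-en-2-yl)cyclobutyl]methyl}-2-(3-methylbut-2-en-1-yl)propanedioate | C=C(C)[C@H]1[C@H](C[C@](C(=O)OC)(CC=C(C)C)C(=O)OC(C)(C)C)CC1(C)C | intermediate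
19 | 1-methyl 3-trimethylsilyl (2R)-2-{[(1S,2R)-3,3-dimethyl-2-(prop-1-en-2-yl)cyclobutyl]methyl}-2-(3-methylbut-2-en-1-yl)propanedioate (not isolated) | C=C(C)[C@H]1[C@H](C[C@](C(=O)OC)(CC=C(C)C)C(=O)O[Si](C)(C)C)CC1(C)C | intermediate
20 | (2S)-2-{[(1S,2R)-3,3-dimethyl-2-(prop-1-en-2-yl)cyclobutyl]methyl}-2-(methoxycarbonyl)-5-methylhex-4-enoic acid | C=C(C)[C@H]1[C@H](C[C@](C(=O)OC)(CC=C(C)C)C(=O)O)CC1(C)C | intermediate
21 | acetylacetone (pentane-2,4-dione) | CC(=O)CC(C)=O | starting material
22 | acetone | CC(C)=O | starting material
23 | 6-hydroxy-6-methylheptane-2,4-dione (not isolated) | CC(=O)CC(=O)CC(C)(C)O | intermediate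
24 | 2,2,6-trimethyl-2,3-dihydro-4H-pyran-4-one | CC1=CC(=O)CC(C)(C)O1 | intermediate
25 | methyl (2R)-2-(chlorocarbonyl)-2-{[(1S,2R)-3,3-dimethyl-2-(prop-1-en-2-yl)cyclobutyl]methyl}-5-methylhex-4-enoate (not isolated) | C=C(C)[C@H]1[C@H](C[C@](C(=O)OC)(CC=C(C)C)C(Cl)=O)CC1(C)C | intermediate
26 | methyl (2S)-2-{[(1S,2R)-3,3-dimethyl-2-(prop-1-en-2-yl)cyclobutyl]methyl}-4-(6,6-dimethyl-4-oxo-5,6-dihydro-4H-pyran-2-yl)-2-(3-methylbut-2-en-1-yl)-3-oxobutanoate (seco ester; keto form drawn) | C=C(C)[C@H]1[C@H](C[C@](C(=O)OC)(CC=C(C)C)C(=O)CC2=CC(=O)CC(C)(C)O2)CC1(C)C | intermediate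
27 | (6R)-6-{[(1S,2R)-3,3-dimethyl-2-(prop-1-en-2-yl)cyclobutyl]methyl}-5-hydroxy-2,2-dimethyl-6-(3-methylbut-2-en-1-yl)-2,3-dihydro-4H-chromene-4,7(6H)-dione (core; C-8 unsubstituted) | C=C(C)[C@H]1[C@H](C[C@]2(CC=C(C)C)C(=O)C=C3OC(C)(C)CC(=O)C3=C2O)CC1(C)C | intermediate
28 | (E)-hex-2-enal | CCC/C=C/C=O | starting material
29 | (3R)-3-[C-8 of core 27]hexanal: the aldehyde analogue of 32, CHO in place of CO2H (not isolated) | C=C(C)[C@H]1[C@H](C[C@]2(CC=C(C)C)C(=O)C([C@H](CCC)CC=O)=C3OC(C)(C)CC(=O)C3=C2O)CC1(C)C | intermediate
30 | lactol: cyclic hemiacetal of 29 with the aldehyde carbon bonded to O-7 (2-hydroxy-3,4-dihydro-2H-pyran fused at O-7/C-8; ring A as the 5-oxo tautomer; both anomers; other centres as in 32) | C=C(C)[C@H]1[C@H](C[C@]2(CC=C(C)C)C3=C([C@H](CCC)CC(O)O3)C4=C(C(=O)CC(C)(C)O4)C2=O)CC1(C)C | intermediate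
31 | enol δ-lactone of 32: side-chain carboxyl closed on O-7 (pyrano[2,3-f]chromene-4,5,8-trione skeleton; ring C, C-6 and C-1″ as in 32) | C=C(C)[C@H]1[C@H](C[C@]2(CC=C(C)C)C3=C([C@H](CCC)CC(=O)O3)C4=C(C(=O)CC(C)(C)O4)C2=O)CC1(C)C | intermediate
32 | (3R)-3-[(6R)-6-{[(1S,2R)-3,3-dimethyl-2-(prop-1-en-2-yl)cyclobutyl]methyl}-5-hydroxy-2,2-dimethyl-6-(3-methylbut-2-en-1-yl)-4,7-dioxo-3,4,6,7-tetrahydro-2H-chromen-8-yl]hexanoic acid | C=C(C)[C@H]1[C@H](C[C@]2(CC=C(C)C)C(=O)C([C@H](CCC)CC(=O)O)=C3OC(C)(C)CC(=O)C3=C2O)CC1(C)C | target

## Step count and uncertain steps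

Total: 20 steps. Longest linear sequence: 19 steps (steps 1–14 and 16–20); step 15 is the one-step side branch.

**Step 5 (key step).** The methyl group is a small director, so some cycloaddition syn to it, and some head-to-head orientation, may occur. Because step 8 erases the carbinol centre, any syn adduct carried that far would become the enantiomeric ring C. The diastereomers therefore have to be removed at 8, 9 or 10, where they are still distinguishable.
Fallback: the ring is built with a bulkier, more strongly polarised alkene and the gem-dimethyl group is installed afterwards. Starting from 6, photocycloaddition with 1,1-diethoxyethylene should give the 6,6-diethoxy analogue of 8, acetal F1. Mild aqueous acid gives cyclobutanone F2. Ph3P=CH2 gives the methylidene lactone F3. Et2Zn/CH2I2 gives the spirocyclopropane F4. Hydrogenolysis of the unsubstituted cyclopropane bond (H2, PtO2, AcOH) converts F4 into 8, where the route is rejoined.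

**Step 7.** Enolisation of a dialkyl amide on a four-membered ring, next to an alkoxide, is slow. The equilibration may stall before the trans isomer dominates.
Fallback: the inversion is moved to the aldehyde stage, where only the right carbon is acidic. Starting from 9, Dess–Martin oxidation gives the cis keto amide F5. Non-basic methylenation (Zn, CH2Br2, TiCl4), which should not touch the ketone α-centre, gives the cis isopropenyl amide F6. iBu2AlH gives the cis aldehyde F7, which K2CO3 in MeOH equilibrates to the trans aldehyde 13. The price is that F5 must be handled without base, since inversion next to its ketone would lead to the enantiomeric ring.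

**Step 13.** The ion-paired enolate of this bulky α-substituent may be alkylated with low facial discrimination, or too slowly to outrun the uncatalysed interfacial reaction. The result would be a mixture of C-6 epimers.
Fallback: C-6 is set after, not during, the alkylation. Starting from 13, condensation with dimethyl malonate gives the alkylidene diester F8 and NaBH4 gives the alkylmalonate F9. NaH and 17 give the prochiral dimethyl dialkylmalonate F10. Pig liver esterase (pH 7–8 buffer, DMSO co-solvent) hydrolyses one of the two methyl esters to give half-acid 20. This also bypasses step 14. The enzyme's preference for this substrate would have to be established first.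

**Step 16.** Proton abstraction at C-3 of 24 instead of the γ-methyl, or O-acylation of the dienolate, would divert the hindered acid chloride.
Fallback: the acyl acceptor is used in its open-chain form, whose polyanion has only one terminal carbanion. Starting from 25 and isolated hydroxy diketone 23, LiN(iPr)2 (3 equiv) gives the alkoxide-dianion of 23, and acylation at its terminal methyl group gives the hydroxy triketo ester F11. Pyridinium p-toluenesulfonate in CH2Cl2 closes and dehydrates the hemiketal to seco ester 26.

**Step 18.** The hindered, rather acidic nucleophile may add slowly, so an acid-catalysed background addition without catalyst control could lower the selectivity at C-1″. The adduct could also revert by retro-Michael reaction.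
Fallback: the enal is activated at the acid oxidation level. Starting from 27 and 28, a chiral triazolium-derived carbene with 3,3′,5,5′-tetra-tert-butyldiphenoquinone converts 28 into an unsaturated acyl azolium. C-8 adds to it and O-7 is then acylated, which gives lactone 31 directly and rejoins the route there, passing by 30. No new compound is formed.

## Further compounds

F1 | step 5 | 6,6-diethoxy-4-methyl-3-oxabicyclo[3.2.0]heptan-2-one (configuration as in 8) | C[C@@H]1OC(=O)[C@H]2CC(OCC)(OCC)[C@@H]12
F2 | step 5 | 4-methyl-3-oxabicyclo[3.2.0]heptane-2,6-dione (configuration as in 8) | C[C@@H]1OC(=O)[C@H]2CC(=O)[C@@H]12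
F3 | step 5 | 4-methyl-6-methylidene-3-oxabicyclo[3.2.0]heptan-2-one (configuration as in 8) | C[C@@H]1OC(=O)[C@H]2CC(=C)[C@@H]12
F4 | step 5 | 4-methylspiro[3-oxabicyclo[3.2.0]heptane-6,1′-cyclopropan]-2-one (configuration as in 8) | C[C@@H]1OC(=O)[C@H]2CC3(CC3)[C@@H]12
F5 | step 7 | [(1S,2S)-2-acetyl-3,3-dimethylcyclobutyl](morpholin-4-yl)methanone (cis) | CC(=O)[C@H]1[C@@H](C(=O)N2CCOCC2)CC1(C)C
F6 | step 7 | [(1S,2R)-3,3-dimethyl-2-(prop-1-en-2-yl)cyclobutyl](morpholin-4-yl)methanone (cis) | C=C(C)[C@H]1[C@@H](C(=O)N2CCOCC2)CC1(C)C
F7 | step 7 | (1S,2R)-3,3-dimethyl-2-(prop-1-en-2-yl)cyclobutane-1-carbaldehyde (cis) | C=C(C)[C@H]1[C@@H](C=O)CC1(C)C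
F8 | step 13 | dimethyl 2-{[(1S,2R)-3,3-dimethyl-2-(prop-1-en-2-yl)cyclobutyl]methylidene}propanedioate | C=C(C)[C@H]1[C@H](C=C(C(=O)OC)C(=O)OC)CC1(C)C
F9 | step 13 | dimethyl 2-{[(1R,2R)-3,3-dimethyl-2-(prop-1-en-2-yl)cyclobutyl]methyl}propanedioate | C=C(C)[C@H]1[C@H](CC(C(=O)OC)C(=O)OC)CC1(C)C
F10 | step 13 | dimethyl 2-{[(1S,2R)-3,3-dimethyl-2-(prop-1-en-2-yl)cyclobutyl]methyl}-2-(3-methylbut-2-en-1-yl)propanedioate | C=C(C)[C@H]1[C@H](CC(CC=C(C)C)(C(=O)OC)C(=O)OC)CC1(C)C
F11 | step 16 | methyl (2S)-2-{[(1S,2R)-3,3-dimethyl-2-(prop-1-en-2-yl)cyclobutyl]methyl}-9-hydroxy-9-methyl-2-(3-methylbut-2-en-1-yl)-3,5,7-trioxodecanoate | C=C(C)[C@H]1[C@H](C[C@](C(=O)OC)(CC=C(C)C)C(=O)CC(=O)CC(=O)CC(C)(C)O)CC1(C)C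
F0 | step 18 | none | none
A1 | alternative 1 | seco ester: methyl ester at the quaternary malonate carbon, C-7 ketone, C-8 bearing the (R)-1-(tert-butoxycarbonylmethyl)butyl chain and the 6,6-dimethyl-4-oxo-5,6-dihydro-4H-pyran-2-yl ring | C=C(C)[C@H]1[C@H](C[C@](C(=O)OC)(CC=C(C)C)C(=O)C([C@H](CCC)CC(=O)OC(C)(C)C)C2=CC(=O)CC(C)(C)O2)CC1(C)C
A2 | alternative 1 | tert-butyl ester of the target | C=C(C)[C@H]1[C@H](C[C@]2(CC=C(C)C)C(=O)C([C@H](CCC)CC(=O)OC(C)(C)C)=C3OC(C)(C)CC(=O)C3=C2O)CC1(C)C
A3 | alternative 2 | methyl trans-4,4-dimethyl-5-(prop-1-en-2-yl)pyrrolidine-2-carboxylate (configuration matching A4) | C=C(C)[C@H]1N[C@H](C(=O)OC)CC1(C)C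
A4 | alternative 2 | methyl (1R,2R)-3,3-dimethyl-2-(prop-1-en-2-yl)cyclobutane-1-carboxylate (trans) | C=C(C)[C@H]1[C@H](C(=O)OC)CC1(C)C
A5 | alternative 3 | enol δ-lactone of the target, acid closed on O-7 (identical with 31) | C=C(C)[C@H]1[C@H](C[C@]2(CC=C(C)C)C3=C([C@H](CCC)CC(=O)O3)C4=C(C(=O)CC(C)(C)O4)C2=O)CC1(C)C
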